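**Retrosynthetic overview**
1. The last bond made is the ester C(acyl)–O bond. It joins unprotected 2,3-dihydroxybenzoic acid and 20-methylhenicosan-1-ol through a new boron-catalysed dehydrative coupling.
2. 20-Methylhenicosan-1-ol is cut at the C11–C12 sp3–sp3 bond into a 9-methyldecyl Grignard reagent and 11-bromoundecan-1-ol (OH masked in situ as its Mg alkoxide).
3. 1-Chloro-9-methyldecane is cut at C6–C7 into isopentyl Grignard reagent and 1-bromo-6-chlorohexane. The bromide couples and the chloride is kept for the next Grignard reagent.
4. No ring is formed. The only ring (the catechol arene) is bought as 2,3-dihydroxybenzoic acid, and there is no stereocentre to set.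

Assumption: the SMILES has no stereocentre and no stereogenic double bond. The target, 20-methylhenicosyl 2,3-dihydroxybenzoate (C29H50O4), and every numbered compound are therefore achiral, and no stereocontrol is needed.

**Step 1**
Reactants: 1 1-bromo-3-methylbutane (isopentyl bromide); 2 1-bromo-6-chlorohexane
Product: 4 1-chloro-9-methyldecane, via isopentylmagnesium bromide 3 (not isolated)
Conditions: 1, Mg, THF, 40 °C; then 2, Li2CuCl4 (2 mol %), THF, 0 °C → rt; aq. NH4Cl; distillation
Reagents that add atoms: none
Why: In this copper-catalysed Kumada-type (Kochi–Tamura) sp3–sp3 cross-coupling, the alkylcuprate formed from 3 displaces the primary bromide of 2 far faster than the chloride, so the C–Cl end survives as the handle for the next Grignard reagent and no stereocentre is formed.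

**Step 2**
Reactants: 4 1-chloro-9-methyldecane; 5 11-bromoundecan-1-ol
Product: 9 20-methylhenicosan-1-ol, via (9-methyldecyl)magnesium chloride 6 (not isolated), via chloromagnesium 11-bromoundecan-1-olate 7 (not isolated), via chloromagnesium 20-methylhenicosan-1-olate 8 (not isolated)
Conditions: 4, Mg (I2 cat.), THF, reflux; separately 5, MeMgCl (1.0 equiv), THF, −20 °C; combine, Li2CuCl4 (3 mol %), NMP (4 equiv), 0 °C → rt; 1 M HCl; recrystallise (acetone)
Reagents that add atoms: none
Why: Primary alkyl chlorides insert Mg cleanly in refluxing THF, and the same Kochi–Tamura Cu-catalysed alkyl–alkyl coupling accepts the bromo alcohol once its OH is masked as the magnesium alkoxide 7, which gives the complete iso-C22 chain (8 + 11 = 19 CH2) without a protecting group or a new stereocentre.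

**Step 3**
Reactants: 9 20-methylhenicosan-1-ol; 10 2,3-dihydroxybenzoic acid
Product: 14 gentiside A (20-methylhenicosyl 2,3-dihydroxybenzoate), via catecholate-mode boronate of the acid 11 (not isolated), via salicylate-mode acyl boronate 12 (not isolated), via catecholate-mode boronate of the ester 13 (not isolated)
Conditions: 9 (1.0 equiv), 10 (1.05 equiv), 3,4,5-F3C6H2B(OH)2 (10 mol %), PhMe (0.3 M), reflux, 4 Å MS (Soxhlet), Ar, 24 h; aq. sorbitol wash
Reagents that add atoms: none
Why: Proposed new method: this is a "chelate-mode-switch" boronic-acid-catalysed 1:1 dehydrative esterification of an unprotected catechol acid, in which the electron-poor boronic acid condenses reversibly with 10 to give the catecholate chelate 11, which equilibrates with the six-membered salicylate-type chelate 12; 12 is a cyclic acyl boronate (mixed anhydride) whose acyl oxygen donates into the empty boron p-orbital, so the otherwise H-bond-deactivated, electron-rich carboxyl carbon becomes electrophilic enough for attack by the primary alcohol 9; as the acyl O–B bond breaks, the free C3–OH closes on boron to give the more stable five-membered catechol boronate 13, which makes acyl transfer irreversible, keeps both phenols masked against O-acylation and oxidation, and passes boron to fresh 10 by fast catechol exchange (releasing 14 and regenerating 11) while the sieves remove water; the closest known reaction type is boric-acid or arylboronic-acid-catalysed dehydrative esterification of α-hydroxy acids and amidation via (acyloxy)boron intermediates, which has not been shown for catechol or salicyl carboxylic acids with an equimolar fatty alcohol; no stereocentre is formed.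

**Compound list**
1 | 1-bromo-3-methylbutane | CC(C)CCBr | starting material
2 | 1-bromo-6-chlorohexane | ClCCCCCCBr | starting material
3 | isopentylmagnesium bromide | CC(C)CC[Mg]Br | intermediate
4 | 1-chloro-9-methyldecane | CC(C)CCCCCCCCCl | intermediate
5 | 11-bromoundecan-1-ol | OCCCCCCCCCCCBr | starting material
6 | (9-methyldecyl)magnesium chloride | CC(C)CCCCCCCC[Mg]Cl | intermediate
7 | chloromagnesium 11-bromoundecan-1-olate | BrCCCCCCCCCCCO[Mg]Cl | intermediate
8 | chloromagnesium 20-methylhenicosan-1-olate | CC(C)CCCCCCCCCCCCCCCCCCCO[Mg]Cl | intermediate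
9 | 20-methylhenicosan-1-ol | CC(C)CCCCCCCCCCCCCCCCCCCO | intermediate
10 | 2,3-dihydroxybenzoic acid | OC(=O)c1cccc(O)c1O | starting material
11 | 2-(3,4,5-trifluorophenyl)-1,3,2-benzodioxaborole-4-carboxylic acid (catecholate-mode chelate of 10) | OC(=O)c1cccc2OB(c3cc(F)c(F)c(F)c3)Oc12 | intermediate
12 | 8-hydroxy-2-(3,4,5-trifluorophenyl)-4H-1,3,2-benzodioxaborinin-4-one (salicylate-mode acyl boronate of 10) | O=C1OB(c2cc(F)c(F)c(F)c2)Oc3c(O)cccc13 | intermediate
13 | 20-methylhenicosyl 2-(3,4,5-trifluorophenyl)-1,3,2-benzodioxaborole-4-carboxylate | CC(C)CCCCCCCCCCCCCCCCCCCOC(=O)c1cccc2OB(c3cc(F)c(F)c(F)c3)Oc12 | intermediate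
14 | gentiside A, 20-methylhenicosyl 2,3-dihydroxybenzoate (achiral) | CC(C)CCCCCCCCCCCCCCCCCCCOC(=O)c1cccc(O)c1O | target

**Step count**
- Total step count: 3.
- Longest linear sequence: 3 (1 → 4 → 9 → 14).

**Steps most likely to fail**

*Step 3 (the new method).*
- Risk: boron may stay parked in the catecholate chelates 11 and 13. Compound 10 is also poorly soluble in toluene, so turnover may be too slow.
- The fallback uses known chemistry. It sets out from 9 (with 10) and comes back at 14.
- It is a chemoselective Mitsunobu esterification (PPh3 and DIAD, 1.05 equiv each, THF, 0 °C → rt).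
- Only the carboxylic acid (pKa about 3, against 9 or more for the phenols) protonates the betaine.
- Alcohol 9 is activated as (20-methylhenicosyloxy)triphenylphosphonium 2,3-dihydroxybenzoate F1, and the carboxylate attacks the primary carbon by SN2.
- The alkyl C–O bond is therefore made instead of the acyl C–O bond, again without phenol protection.

*Step 2.*
- Risk: sluggish Mg insertion into the chloride, Wurtz dimer formation, or a heterogeneous alkoxide 7 that couples poorly.
- The fallback sets out from 4 and comes back at 9.
- A Finkelstein exchange (NaI, acetone, reflux) gives 1-iodo-9-methyldecane F2.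
- Commercial undec-10-yn-1-ol (C#CCCCCCCCCCO) is deprotonated twice (n-BuLi 2.1 equiv, THF/DMPU, −78 → 0 °C) to lithium 11-lithioundec-10-yn-1-olate F3.
- The acetylide carbon of F3 is alkylated by F2. After a water quench this gives 20-methylhenicos-10-yn-1-ol F4.
- Full hydrogenation (H2 1 atm, Pd/C, EtOAc) delivers 9.

*Step 1.*
- Risk: eroded Br/Cl selectivity (double coupling) or homocoupling products that are hard to distil away.
- The fallback sets out from 2 and comes back at 4.
- PPh3 in refluxing MeCN gives (6-chlorohexyl)triphenylphosphonium bromide F5.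
- NaHMDS (THF, −78 °C) gives (6-chlorohexylidene)triphenylphosphorane F6. It is trapped at once with commercial 3-methylbutanal (CC(C)CC=O) in a Wittig olefination to give (Z)-1-chloro-9-methyldec-6-ene F7.
- Hydrogenation (H2, Pd/C, EtOAc) leaves the primary C–Cl bond intact and gives 4.

**Further compounds**
F1 | step 3 | (20-methylhenicosyloxy)triphenylphosphonium 2,3-dihydroxybenzoate | CC(C)CCCCCCCCCCCCCCCCCCCO[P+](c1ccccc1)(c1ccccc1)c1ccccc1.[O-]C(=O)c1cccc(O)c1O
F2 | step 2 | 1-iodo-9-methyldecane | CC(C)CCCCCCCCI
F3 | step 2 | lithium 11-lithioundec-10-yn-1-olate | [Li]C#CCCCCCCCCCO[Li]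
F4 | step 2 | 20-methylhenicos-10-yn-1-ol | CC(C)CCCCCCCCC#CCCCCCCCCCO
F5 | step 1 | (6-chlorohexyl)triphenylphosphonium bromide | ClCCCCCC[P+](c1ccccc1)(c1ccccc1)c1ccccc1.[Br-]
F6 | step 1 | (6-chlorohexylidene)triphenylphosphorane | ClCCCCCC=P(c1ccccc1)(c1ccccc1)c1ccccc1
F7 | step 1 | (Z)-1-chloro-9-methyldec-6-ene | CC(C)C/C=C\CCCCCCl
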